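# Proposed total synthesis of CNP0308003.0 (17)

## The problem

Target 17 (C30H22O16) is an achiral, linear pentamer of 1,2,3,5-tetrahydroxybenzene. It has five benzene rings, four diaryl ether bridges, twelve free hydroxyl groups and no C–C bond between rings.

The rings are lettered A to E, from the 2,4,6-trihydroxyphenoxy end to the 3,4,5-trihydroxyphenoxy end. Each ring is numbered so that C1 stands between two CH groups (C2, C6) and C4 stands between two oxygen-bearing carbons (C3, C5). Every bridge is then C4(ring n)–O–C1(ring n+1). The chain therefore runs head to tail and offers no symmetry for a two-directional synthesis.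

The hardest feature is the bridge itself. It joins two very electron-rich arenes, and its C4 side carries two ortho oxygens. This is the worst case for any O-arylation, and it occurs four times.

No stereocentre exists. What must be controlled is regiochemistry (para bridges only, one direction) and chain length (exactly five rings).

The free dodecaphenol has a pyrogallol end ring and hydroquinone-type inner rings, so it is oxidised by air as soon as base is present. The phenols must be freed last and under acid.

The feature that makes the key step possible lies in rings B and D. The oxygens on C1, C3 and C5 form a phloroglucinol (triketide) pattern, and C4 is the oxygenated terminal carbon of that triketide. Each of these rings is thus a constitutional isomer of a 2-pyrone: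

| Pyrone atom | Arene atom |
|---|---|
| C4 | C1 |
| C3 and C5 | C2 and C6 |
| lactone carbon C2 and C6 | C3 and C5 |
| exocyclic CH2 on C6 | C4 |

In that pyrone both bridge-bearing carbons are ordinary electrophiles: one is a vinylogous acyl carbon and the other a primary allylic carbon.

## Retrosynthesis

**17 ⇒ 16.** Eight O–CH3 bonds on rings A, C and E are cut. Methyl is chosen because the three arene building blocks can be bought as methyl ethers. The four hydroxyl groups of rings B and D are only created in the step before, so they never need protection. The forward reaction must cleave eight aryl methyl ethers in acid without touching a diaryl ether.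

**16 ⇒ 12 (key step).**
- *Cut.* The C3–C4 bond of ring B and the C3–C4 bond of ring D (arene numbering) are cut. Each C3 is reconnected as a lactone carbonyl to the oxygen on C5. Rings B and D become 2-pyrones, and 16 becomes its isomer 12.
- *Against the neighbouring cuts.* A cut at C1–C2 would make C1 an ester carbon, and the Claisen condensation would expel the aryloxide that has to stay. A cut at C2–C3 keeps both oxygens, but it places the C4 oxygen on a crowded carbon between two carbonyl groups and has no stable cyclic mask. Only the C3–C4 cut leaves C4 as a primary CH2–OAr and C1 as an enol aryl ether. Its mask is a stable heteroaromatic ring.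
- *Why B and D.* They are the smallest sufficient set, because each touches two bridges and two new rings therefore cover all four.
- *Simplification.* Compound 12 contains no diaryl ether. Its four bridges are two primary alkyl aryl ethers and two vinylogous aryl esters.
- *Demand on the forward reaction.* It must transfer the lactone acyl carbon from O to the CH2 carbon, twice, without loss of the aryloxy group on pyrone C4.

**12 ⇒ 10 + 11.** The bond between pyrone C4 of the future ring B and the oxygen of ring A is cut. The hindered phenol 11 brings its own C4(A)–O bond. It only has to add to an unhindered vinylogous acyl bromide, which is far easier than attacking an arene. The forward reaction must choose C4–Br of 10 over the C4–OAr group of the other pyrone.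

**10 ⇒ 9 + 3.** The CH2–O bond between the future ring B and ring C is cut. This is the bond that becomes the doubly ortho-substituted C4(B)–O bridge, and here it is a Williamson ether synthesis on a primary bromide. In the linchpin 3 the CH2Br group reacts before C4–Br. Each pyrone therefore meets first the phenol that will sit on its CH2 and then the phenol for C4, and this fixes the direction of growth as E to A.

**9 ⇒ 7 ⇒ 5 + 6.** First the C1(C)–O bond is traced back to a C–B bond. Then the bond from pyrone C4 of the future ring D to the hindered oxygen of ring C is cut. Ring C has to react first through its hindered oxygen and later through its unhindered one, which is the reverse of the natural order in the free hydroquinone. The purchasable boronate 6 hides the unhindered oxygen without a protecting-group step. The forward reactions are an addition–elimination followed by a mild ipso-hydroxylation.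

**5 ⇒ 3 + 4.** The CH2–O bond between the future ring D and ring E is cut, with the same logic and the same linchpin as for 10. One building block thus serves for both new rings.

**3 ⇒ 2 ⇒ 1.** The C–Br bonds are cut. Both electrophilic sites are installed on triacetic acid lactone 1, which already holds all six carbons of a ring in the right oxidation pattern.

## Roads not taken

**Alternative 1:** The cut is each O–C1 bond, one ring at a time.
- *Forward key step.* A copper-catalysed Ullmann coupling (CuI, picolinic acid, K3PO4, hot DMSO) joins a 2,6-dimethoxyphenol, first 11, to 2-(benzyloxy)-5-bromo-1,3-dimethoxybenzene A1. This gives the dimer A2, which is debenzylated and coupled again.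
- *Why the chosen plan is better.* Every coupling pairs a di-ortho-substituted, chelating, electron-rich phenoxide with an electron-rich bromide. Both the activation of the C–Br bond at monovalent copper and the C–O bond-forming step are slow, while reduction of the bromide and oxidation of the phenoxide compete. The difficulty is met four times, on ever larger substrates, in a strictly linear couple/deprotect sequence. The chosen plan performs no O-arylation at all.

**Alternative 2:** The cut is the same O–C1 bond, but the acceptor ring carries a para formyl group that later becomes the C4 oxygen.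
- *Forward key step.* SNAr of 11 on 4-fluoro-2,6-dimethoxybenzaldehyde A3 gives aldehyde A4. Baeyer–Villiger oxidation and formate hydrolysis give phenol A5, and the pair of steps is repeated three more times.
- *Why the chosen plan is better.* The step count is about the same as in the chosen route. The formyl group of A3, however, is twisted by two ortho methoxy groups and fed by their donation, so the hindered phenoxide needs forcing conditions at an aromatic carbon. A peracid must also be used four times on oligomers that gain electron-rich rings each round. One bridge is gained per two steps with no convergence, so the difficulty is repeated rather than removed.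

**Alternative 3:** The cut is all O–C1 bonds at once, by union of two centres of like polarity.
- *Forward key step.* Anodic or aerobic (copper–amine or laccase) oxidation of syringic acid A6 gives a phenoxyl radical. It couples through oxygen to the ipso carbon of a second unit with loss of CO2, as in poly(phenylene oxide) synthesis. This would lead to the pentameric acid A7.
- *Why the chosen plan is better.* The connectivity and direction are right, but the quinone-ketal redistribution inherent in this mechanism equilibrates chain lengths, so nothing stops growth at five rings. The product phenols are oxidised more easily than the monomer. The terminal carboxyl group would still have to be degraded to a hydroxyl group. The chosen plan fixes chain length and direction by construction.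

Key step: step 8

Assumption: the SMILES has no stereodescriptor and the diaryl ether axes rotate freely, so no stereochemical step is planned; 1, 4, 6 and 11 are taken as purchasable.

## Route

Step 1
Reactants: 1 4-hydroxy-6-methyl-2H-pyran-2-one (triacetic acid lactone)
Product: 2 4-bromo-6-methyl-2H-pyran-2-one
Conditions: n-Bu4NBr, P2O5, toluene, 100 °C
Reagents that add atoms: tetrabutylammonium bromide, CCCC[N+](CCCC)(CCCC)CCCC.[Br-]
Why: Dehydrative bromination of a vinylogous acid: P2O5 turns the 4-OH into a phosphate leaving group and bromide replaces it by addition–elimination at C4. The conversion is well precedented for 4-hydroxy-2-pyrones.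

Step 2
Reactants: 2 4-bromo-6-methyl-2H-pyran-2-one
Product: 3 4-bromo-6-(bromomethyl)-2H-pyran-2-one
Conditions: NBS (1.0 equiv), AIBN (cat.), PhCF3, reflux
Reagents that add atoms: N-bromosuccinimide, O=C1CCC(=O)N1Br
Why: Wohl–Ziegler bromination; the C6-methyl group gives a radical delocalised over the pyrone, as in the known bromination of 4-methoxy-6-methyl-2-pyrone. The 4-bromo substituent makes the ring too electron-poor for ionic bromination at C3, and one equivalent of NBS limits dibromination.

Step 3
Reactants: 3 4-bromo-6-(bromomethyl)-2H-pyran-2-one; 4 3,4,5-trimethoxyphenol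
Product: 5 4-bromo-6-[(3,4,5-trimethoxyphenoxy)methyl]-2H-pyran-2-one
Conditions: K2CO3, acetone, 0 °C to rt, slight excess of 3
Reagents that add atoms: none
Why: Williamson ether synthesis; SN2 at the primary allylic bromide next to an electron-poor ring should outrun addition–elimination at C4–Br at low temperature. This bond becomes the hindered C4(D)–O bridge.

Step 4
Reactants: 5 4-bromo-6-[(3,4,5-trimethoxyphenoxy)methyl]-2H-pyran-2-one; 6 2,6-dimethoxy-4-(4,4,5,5-tetramethyl-1,3,2-dioxaborolan-2-yl)phenol
Product: 7 4-[2,6-dimethoxy-4-(4,4,5,5-tetramethyl-1,3,2-dioxaborolan-2-yl)phenoxy]-6-[(3,4,5-trimethoxyphenoxy)methyl]-2H-pyran-2-one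
Conditions: K2CO3, DMF, rt to 40 °C
Reagents that add atoms: none
Why: Vinylogous acyl substitution (addition–elimination) of a 4-halo-2-pyrone by a phenoxide. C4 lies between two CH groups, so the hindrance of the 2,6-dimethoxyphenoxide matters little, and the pinacol boronate is inert to carbonate.

Step 5
Reactants: 7 4-[2,6-dimethoxy-4-(4,4,5,5-tetramethyl-1,3,2-dioxaborolan-2-yl)phenoxy]-6-[(3,4,5-trimethoxyphenoxy)methyl]-2H-pyran-2-one
Product: 9 4-(4-hydroxy-2,6-dimethoxyphenoxy)-6-[(3,4,5-trimethoxyphenoxy)methyl]-2H-pyran-2-one, via aryl pinacol borate 8 (not isolated)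
Conditions: 30% aq H2O2 (1.5 equiv), phosphate buffer pH 8, THF, 0 °C to rt
Reagents that add atoms: hydrogen peroxide, OO
Why: Ipso-hydroxylation of an aryl boronate by 1,2-shift of the aryl group from boron to oxygen, followed by hydrolysis of borate 8 in the same medium. The near-neutral buffer keeps the hydroperoxide anion scarce, so the lactone and the vinylogous aryl ester should survive.

Step 6
Reactants: 9 4-(4-hydroxy-2,6-dimethoxyphenoxy)-6-[(3,4,5-trimethoxyphenoxy)methyl]-2H-pyran-2-one; 3 4-bromo-6-(bromomethyl)-2H-pyran-2-one
Product: 10 4-bromo-6-{[3,5-dimethoxy-4-({2-oxo-6-[(3,4,5-trimethoxyphenoxy)methyl]-2H-pyran-4-yl}oxy)phenoxy]methyl}-2H-pyran-2-one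
Conditions: K2CO3, acetone, 0 °C to rt, 3 (1.3 equiv)
Reagents that add atoms: none
Why: Williamson ether synthesis as in step 3, now with the unhindered C1 hydroxyl of ring C. The CH2Br group is a far better electrophile than either C4–Br or the donor-deactivated C4–OAr carbon of the pyrone already present.

Step 7
Reactants: 10 4-bromo-6-{[3,5-dimethoxy-4-({2-oxo-6-[(3,4,5-trimethoxyphenoxy)methyl]-2H-pyran-4-yl}oxy)phenoxy]methyl}-2H-pyran-2-one; 11 2,4,6-trimethoxyphenol
Product: 12 6-{[3,5-dimethoxy-4-({2-oxo-6-[(3,4,5-trimethoxyphenoxy)methyl]-2H-pyran-4-yl}oxy)phenoxy]methyl}-4-(2,4,6-trimethoxyphenoxy)-2H-pyran-2-one (bis-pyrone)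
Conditions: K2CO3, DMF, rt to 40 °C
Reagents that add atoms: none
Why: Addition–elimination as in step 4. Bromide on C4 is the better leaving group and sits on the more electrophilic pyrone, so the aryloxy group of the other pyrone should not be exchanged.

Step 8
Reactants: 12 6-{[3,5-dimethoxy-4-({2-oxo-6-[(3,4,5-trimethoxyphenoxy)methyl]-2H-pyran-4-yl}oxy)phenoxy]methyl}-4-(2,4,6-trimethoxyphenoxy)-2H-pyran-2-one (bis-pyrone)
Product: 16 5-(2,4,6-trimethoxyphenoxy)-2-{4-[3,5-dihydroxy-4-(3,4,5-trimethoxyphenoxy)phenoxy]-3,5-dimethoxyphenoxy}benzene-1,3-diol (octamethyl ether of the target), via dipotassium bis-dienolate 13 (not isolated), via ring-opened bis-ketene enolate 14 (not isolated), via tetrapotassium tetraphenolate 15 (not isolated)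
Conditions: KOt-Bu (8 equiv), THF, argon, 0 °C to 65 °C; then degassed 1 M HCl, 0 °C
Reagents that add atoms: none
Why: Proposed new method: KOt-Bu removes one proton from each C6–CH2–OAr group of 12 to give bis-dienolate 13, whose charge rests on the lactone carbonyl oxygen, so that the C2–O1 bond of each pyrone can break in E1cB fashion to the dienylketene enolate 14, which keeps C3 and C6 cis on the C4=C5 double bond. Rotation about C5–C6 brings the enolate carbon (the former CH2) to the ketene carbon C2, and the new C–C bond forms, once for ring B and once for ring D, as a 6π closure of an oxido-dienylketene (equally a 6-(enolendo)-exo-dig C-acylation); tautomerisation and further base give tetraphenolate 15, which acid turns into 16. tert-Butoxide that adds to C2 of residual neutral pyrone, or tert-butanol that adds to the ketene, only opens a second channel to the same bond, a 6-(enolendo)-exo-trig Claisen condensation of the open-chain ester, so both channels converge. The closest known reaction types are the alkoxide-induced recyclisation of 4-alkoxy-6-methyl-2-pyrones to 5-alkoxyresorcinols, the base-induced rearrangement of enol lactones to cyclic 1,3-diketones and the dienylketene closure that ends cyclobutenone benzannulations; new here are the oxygen on the exocyclic carbon, the aryloxy group on C4, the non-exchanging base and the twofold use. The step needs C- over O-acylation: O-acylation only returns the pyrone and is reversible, C-acylation ends in an aromatic phenolate and is not, and the six-carbon chain allows no aldol mode and no other ring size. It also needs the C4–OAr bonds to survive, since a 4-aryloxy-2-pyrone is a vinylogous aryl ester, which is why methoxide is avoided; the dienolate is no longer an electrophile, and the two ortho methoxy groups of rings A and C stand over both faces of pyrone C4 and keep the bulky tert-butoxide away. No stereocentre is formed.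

Step 9
Reactants: 16 5-(2,4,6-trimethoxyphenoxy)-2-{4-[3,5-dihydroxy-4-(3,4,5-trimethoxyphenoxy)phenoxy]-3,5-dimethoxyphenoxy}benzene-1,3-diol
Product: 17 5-(2,4,6-trihydroxyphenoxy)-2-{4-[3,5-dihydroxy-4-(3,4,5-trihydroxyphenoxy)phenoxy]-3,5-dihydroxyphenoxy}benzene-1,3-diol (CNP0308003.0)
Conditions: BBr3 (20 equiv), CH2Cl2, argon, -78 °C to rt; then degassed H2O, 0 °C
Reagents that add atoms: none
Why: BBr3 cleavage of aryl methyl ethers, with bromide attacking the methyl carbon of the boron-complexed ether. The diaryl ether bridges offer no sp3 carbon and stay intact, and the acidic, oxygen-free medium protects the dodecaphenol from autoxidation.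

## Compound list

1 | 4-hydroxy-6-methyl-2H-pyran-2-one | CC1=CC(O)=CC(=O)O1 | starting material
2 | 4-bromo-6-methyl-2H-pyran-2-one | CC1=CC(Br)=CC(=O)O1 | intermediate
3 | 4-bromo-6-(bromomethyl)-2H-pyran-2-one | BrCC1=CC(Br)=CC(=O)O1 | intermediate
4 | 3,4,5-trimethoxyphenol | COc1cc(O)cc(OC)c1OC | starting material
5 | 4-bromo-6-[(3,4,5-trimethoxyphenoxy)methyl]-2H-pyran-2-one | COc1cc(OCC2=CC(Br)=CC(=O)O2)cc(OC)c1OC | intermediate
6 | 2,6-dimethoxy-4-(4,4,5,5-tetramethyl-1,3,2-dioxaborolan-2-yl)phenol | COc1cc(cc(OC)c1O)B1OC(C)(C)C(C)(C)O1 | starting material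
7 | boronate pyrone (rings C and E, pyrone D) | COc1cc(OCC2=CC(Oc3c(OC)cc(cc3OC)B4OC(C)(C)C(C)(C)O4)=CC(=O)O2)cc(OC)c1OC | intermediate
8 | aryl pinacol borate from 7 (not isolated) | COc1cc(OCC2=CC(Oc3c(OC)cc(OB4OC(C)(C)C(C)(C)O4)cc3OC)=CC(=O)O2)cc(OC)c1OC | intermediate
9 | 4-(4-hydroxy-2,6-dimethoxyphenoxy)-6-[(3,4,5-trimethoxyphenoxy)methyl]-2H-pyran-2-one | COc1cc(OCC2=CC(Oc3c(OC)cc(O)cc3OC)=CC(=O)O2)cc(OC)c1OC | intermediate
10 | bromo bis-pyrone | COc1cc(OCC2=CC(Oc3c(OC)cc(OCC4=CC(Br)=CC(=O)O4)cc3OC)=CC(=O)O2)cc(OC)c1OC | intermediate
11 | 2,4,6-trimethoxyphenol | COc1cc(OC)c(O)c(OC)c1 | starting material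
12 | bis-pyrone, isomer of 16 | COc1cc(OCC2=CC(Oc3c(OC)cc(OCC4=CC(Oc5c(OC)cc(OC)cc5OC)=CC(=O)O4)cc3OC)=CC(=O)O2)cc(OC)c1OC | intermediate
13 | dipotassium bis-dienolate of 12 (not isolated; delocalised anion, exocyclic geometry not fixed) | [K+].[K+].COc1cc(OC=C2C=C(Oc3c(OC)cc(OC=C4C=C(Oc5c(OC)cc(OC)cc5OC)C=C([O-])O4)cc3OC)C=C([O-])O2)cc(OC)c1OC | intermediate
14 | ring-opened bis-ketene enolate, dipotassium salt (not isolated) | [K+].[K+].COc1cc(OC=C([O-])/C=C(/Oc2c(OC)cc(OC=C([O-])/C=C(/Oc3c(OC)cc(OC)cc3OC)C=C=O)cc2OC)C=C=O)cc(OC)c1OC | intermediate
15 | tetrapotassium tetraphenolate of 16 (not isolated) | [K+].[K+].[K+].[K+].COc1cc(Oc2c([O-])cc(Oc3c(OC)cc(Oc4c([O-])cc(Oc5c(OC)cc(OC)cc5OC)cc4[O-])cc3OC)cc2[O-])cc(OC)c1OC | intermediate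
16 | octamethyl ether of the target (rings A, C and E methylated, rings B and D free) | COc1cc(Oc2c(O)cc(Oc3c(OC)cc(Oc4c(O)cc(Oc5c(OC)cc(OC)cc5OC)cc4O)cc3OC)cc2O)cc(OC)c1OC | intermediate
17 | CNP0308003.0 | Oc1cc(O)c(Oc2cc(O)c(Oc3cc(O)c(Oc4cc(O)c(Oc5cc(O)c(O)c(O)c5)c(O)c4)c(O)c3)c(O)c2)c(O)c1 | target

## Step count and least certain steps

Total steps: 9. Longest linear sequence: 9 (1, 2, 3, 5, 7, 9, 10, 12, 16, 17). Linchpin 3 enters twice.

**Step 8 (key step, proposed new method).**
- *What may go wrong.* The doubly stabilised dienolate may refuse to open at temperatures the substrate tolerates. Intermolecular condensation, or loss of aryloxide from pyrone C4 by addition–elimination, could then overtake the fold. The reaction may also stop after one ring.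
- *Fallback.* It sets out from 12, comes back at 16, and replaces anionic by cationic activation, using known chemistry throughout.
  - O-Methylation of both lactone carbonyls with Me3OBF4 (CH2Cl2, rt) gives the bis(2-methoxypyrylium) bis(tetrafluoroborate) F1.
  - Water with NaHCO3 adds at the α-carbon C6, and the 2H-pyranol opens electrocyclically, as in pyrylium pseudo-base formation. This gives the bis(methyl (E)-3-aryloxy-5-oxohex-2-enoate) F2.
  - Excess LiN(SiMe3)2 (THF, -78 °C to rt) closes both rings by Claisen condensation to 16.

**Step 3.**
- *What may go wrong.* The unhindered phenoxide may also add to C4–Br, giving substitution at the wrong site or at both sites.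
- *Fallback.* It sets out from 4, comes back at 5, and builds the pyrone around the ether bond instead of alkylating a finished pyrone.
  - 4 and 2-chloro-N-methoxy-N-methylacetamide (K2CO3, KI, acetone) give N-methoxy-N-methyl-2-(3,4,5-trimethoxyphenoxy)acetamide F3.
  - The lithium dienolate of 2,2,6-trimethyl-4H-1,3-dioxin-4-one (LiN(SiMe3)2, THF, -78 °C) acylates on its methyl carbon to give the keto-dioxinone F4.
  - Heating in toluene (110 °C) expels acetone, and the acylketene lactonises to the 4-hydroxy-2-pyrone F5.
  - n-Bu4NBr/P2O5 as in step 1 gives 5.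

**Step 6.**
- *What may go wrong.* The same site competition arises on a valuable substrate. In addition, the phenoxide of 9 may exchange the aryloxy group on C4 of the pyrone already present, which would scramble the chain.
- *Fallback.* It sets out from 2 and 9, comes back at 10, avoids free phenoxide and also bypasses step 2.
  - SeO2 (dioxane, heat) oxidises 2 to 4-bromo-2-oxo-2H-pyran-6-carbaldehyde F6.
  - NaBH4 with CeCl3 (THF/EtOH, -20 °C) gives 4-bromo-6-(hydroxymethyl)-2H-pyran-2-one F7.
  - A Mitsunobu reaction of F7 with 9 (PPh3, DIAD, THF, 0 °C) gives 10, because only the activated CH2–O carbon is electrophilic under these conditions.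

**Step 5.**
- *What may go wrong.* Hydroperoxide may attack the lactone or pyrone C4 and cleave the vinylogous aryl ester. The freed phenol may also be over-oxidised with loss of the pyronyloxy group.
- *Fallback.* It sets out from 5, comes back at 9, and uses no oxidant.
  - 2,6-Dimethoxyhydroquinone is silylated at its unhindered hydroxyl (TBSCl, imidazole, DMF, 0 °C) to 4-[(tert-butyldimethylsilyl)oxy]-2,6-dimethoxyphenol F8.
  - F8 and 5 (K2CO3, DMF) give the silyl ether F9.
  - n-Bu4NF buffered with AcOH (THF, 0 °C) frees 9.

**Step 9.**
- *What may go wrong.* Cleavage of the eight methyl ethers may be incomplete, and the product may oxidise in air during work-up and purification.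
- *Fallback.* It sets out from 16 and comes back at 17 through a stable derivative.
  - The crude product of the BBr3 reaction is acetylated (Ac2O, pyridine) to the dodecaacetate F10.
  - F10 can be chromatographed on silica and freed from partly methylated material.
  - Acidic methanolysis (HCl, MeOH, argon) then gives 17.

## Further compounds

F1 | step 8 | bis(2-methoxypyrylium) bis(tetrafluoroborate) from 12 | COc1cc(OCc2cc(Oc3c(OC)cc(OCc4cc(Oc5c(OC)cc(OC)cc5OC)cc(OC)[o+]4)cc3OC)cc(OC)[o+]2)cc(OC)c1OC.F[B-](F)(F)F.F[B-](F)(F)F
F2 | step 8 | open-chain bis(methyl (E)-3-aryloxy-5-oxohex-2-enoate) | COC(=O)/C=C(/Oc1c(OC)cc(OC)cc1OC)CC(=O)COc1cc(OC)c(O/C(CC(=O)COc2cc(OC)c(OC)c(OC)c2)=C/C(=O)OC)c(OC)c1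
F3 | step 3 | N-methoxy-N-methyl-2-(3,4,5-trimethoxyphenoxy)acetamide | COc1cc(OCC(=O)N(C)OC)cc(OC)c1OC
F4 | step 3 | 2,2-dimethyl-6-[2-oxo-3-(3,4,5-trimethoxyphenoxy)propyl]-4H-1,3-dioxin-4-one | COc1cc(OCC(=O)CC2=CC(=O)OC(C)(C)O2)cc(OC)c1OC
F5 | step 3 | 4-hydroxy-6-[(3,4,5-trimethoxyphenoxy)methyl]-2H-pyran-2-one | COc1cc(OCC2=CC(O)=CC(=O)O2)cc(OC)c1OC
F6 | step 6 | 4-bromo-2-oxo-2H-pyran-6-carbaldehyde | O=CC1=CC(Br)=CC(=O)O1
F7 | step 6 | 4-bromo-6-(hydroxymethyl)-2H-pyran-2-one | OCC1=CC(Br)=CC(=O)O1
F8 | step 5 | 4-[(tert-butyldimethylsilyl)oxy]-2,6-dimethoxyphenol | COc1cc(O[Si](C)(C)C(C)(C)C)cc(OC)c1O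
F9 | step 5 | 4-{4-[(tert-butyldimethylsilyl)oxy]-2,6-dimethoxyphenoxy}-6-[(3,4,5-trimethoxyphenoxy)methyl]-2H-pyran-2-one | COc1cc(OCC2=CC(Oc3c(OC)cc(O[Si](C)(C)C(C)(C)C)cc3OC)=CC(=O)O2)cc(OC)c1OC
F10 | step 9 | dodecaacetate of 17 | CC(=O)Oc1cc(OC(C)=O)c(Oc2cc(OC(C)=O)c(Oc3cc(OC(C)=O)c(Oc4cc(OC(C)=O)c(Oc5cc(OC(C)=O)c(OC(C)=O)c(OC(C)=O)c5)c(OC(C)=O)c4)c(OC(C)=O)c3)c(OC(C)=O)c2)c(OC(C)=O)c1
A1 | alternative 1 | 2-(benzyloxy)-5-bromo-1,3-dimethoxybenzene | COc1cc(Br)cc(OC)c1OCc1ccccc1
A2 | alternative 1 | 2-(benzyloxy)-1,3-dimethoxy-5-(2,4,6-trimethoxyphenoxy)benzene | COc1cc(OC)c(Oc2cc(OC)c(OCc3ccccc3)c(OC)c2)c(OC)c1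
A3 | alternative 2 | 4-fluoro-2,6-dimethoxybenzaldehyde | COc1cc(F)cc(OC)c1C=O
A4 | alternative 2 | 2,6-dimethoxy-4-(2,4,6-trimethoxyphenoxy)benzaldehyde | COc1cc(OC)c(Oc2cc(OC)c(C=O)c(OC)c2)c(OC)c1
A5 | alternative 2 | 2,6-dimethoxy-4-(2,4,6-trimethoxyphenoxy)phenol | COc1cc(OC)c(Oc2cc(OC)c(O)c(OC)c2)c(OC)c1
A6 | alternative 3 | syringic acid (4-hydroxy-3,5-dimethoxybenzoic acid) | COc1cc(cc(OC)c1O)C(O)=O
A7 | alternative 3 | pentameric 2,6-dimethoxy-1,4-phenylene oxide with terminal carboxyl group | OC(=O)c1cc(OC)c(Oc2cc(OC)c(Oc3cc(OC)c(Oc4cc(OC)c(Oc5cc(OC)c(O)c(OC)c5)c(OC)c4)c(OC)c3)c(OC)c2)c(OC)c1
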